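## Retrosynthetic overview

- Rings: A is the benzene core, B the lactone, C the 4-hydroxyphenyl group and D the 4-methoxy-2-pyranone.
- Last disconnection: the C4–ring C bond. This gives a coumarin and 4-hydroxyphenylboronic acid, and an enantioselective rhodium-catalysed 1,4-addition sets 4R.
- Key disconnection: rings A and B of the coumarin together, by a [4+2] ring transformation. 5-Acetyl-6-methyl-2-pyranone supplies C2–C4, C4a, C5, C8, C8a and the 5-methyl. The carbanion of a ring D acetic ester supplies C6 and C7.
- The ring D acetic ester comes from C-methoxycarbonylation of bought 4-methoxy-6-methyl-2-pyranone. The acetylpyranone comes from acetylacetone and methyl propiolate.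
- Ring order: a sacrificial pyranone first, then A and B in one operation. C and D are bought intact, and the stereocentre comes last.

Assumption: 4-methoxy-6-methyl-2H-pyran-2-one (the methyl ether of triacetic acid lactone) counts as a purchasable starting material, and the stereocentre in the SMILES is read as 4R (C4a > aryl > CH2 > H).

## Route

Step 1
Reactants: 1 pentane-2,4-dione (acetylacetone); 2 methyl propiolate
Product: 4 5-acetyl-6-methyl-2H-pyran-2-one, via Michael adduct 3 (not isolated)
Conditions: DBU (0.2 equiv), toluene, 0 → 110 °C, MeOH distilled off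
Reagents that add atoms: none
Why: Base-catalysed Michael addition of the diketone carbon to the ynoate gives 3, whose delocalised enolate can rotate about the former alkene so that the enol oxygen reaches the ester and closes the ring (Michael addition–lactonisation synthesis of 2-pyranones); no stereocentre is formed.

Step 2
Reactants: 5 4-methoxy-6-methyl-2H-pyran-2-one
Product: 6 methyl 2-(4-methoxy-2-oxo-2H-pyran-6-yl)acetate
Conditions: LiN(SiMe3)2 (2.1 equiv), THF, −78 °C; ClCO2Me (1.0 equiv), −78 → −40 °C; 1 M HCl
Reagents that add atoms: methyl chloroformate, COC(=O)Cl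
Why: The 6-methyl group is the vinylogous acidic site of the pyranone and its dienolate is C-acylated at the exocyclic carbon (vinylogous Claisen-type acylation), while the second equivalent of base holds the more acidic product as its enolate and so blocks a second acylation; no stereocentre is formed.

Step 3
Reactants: 4 5-acetyl-6-methyl-2H-pyran-2-one; 6 methyl 2-(4-methoxy-2-oxo-2H-pyran-6-yl)acetate
Product: 9 7-hydroxy-6-(4-methoxy-2-oxo-2H-pyran-6-yl)-5-methyl-2H-chromen-2-one, via ring-opened dienoic acid 7 (not isolated), via cis-cinnamic acid 8 (not isolated)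
Conditions: 6, KOtBu (1.05 equiv), THF–DMF 4:1, 0 °C; add 4, 0 °C → rt; KOtBu (1.05 equiv), 60 °C; then 2 M HCl, rt
Reagents that add atoms: none
Why: Proposed new method: the soft, doubly stabilised carbanion of 6 should add to C6 of 4, which is activated both as the δ-carbon of the pyranone and as the β-carbon of the acetyl enone, and the ring then opens irreversibly to the carboxylate of 7 (cis alkene kept, acid end now inert to nucleophiles); under equilibrating base the enolate of the acetyl methyl group closes on the methyl ester (Dieckmann/Claisen step, loss of MeOH) to a 1,3-dione that tautomerises to the resorcinol 8, the thermodynamic sink, and acidification lactonises this cis-2-hydroxycinnamic acid at once, so ring A and ring B arise in one operation with the substitution pattern fixed by connectivity and not by arene regioselectivity; the closest known reaction types are the carbanion-induced ring transformation of 2H-pyran-2-ones and the Michael–Dieckmann synthesis of resorcinols from malonate-type donors; no stereocentre is formed.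

Step 4
Reactants: 9 7-hydroxy-6-(4-methoxy-2-oxo-2H-pyran-6-yl)-5-methyl-2H-chromen-2-one; 10 4-hydroxyphenylboronic acid
Product: 11 (4R)-7-hydroxy-4-(4-hydroxyphenyl)-6-(4-methoxy-2-oxo-2H-pyran-6-yl)-5-methyl-3,4-dihydro-2H-chromen-2-one
Conditions: Rh(acac)(C2H4)2 (3 mol %), (R)-SEGPHOS (3.3 mol %), 10 (5 equiv), dioxane–H2O 10:1, 60 °C
Reagents that add atoms: none
Why: Hayashi–Miyaura asymmetric 1,4-addition, in which the aryl complex of monovalent rhodium inserts the coumarin C3=C4 bond and water protonates the resulting enolate; the (R)-ligand delivers the aryl group to the face that gives (R)-4-arylchroman-2-ones, the same priority order applies here, so C4 is set as R, and ring D stays untouched because its β-carbon carries the methoxy donor and its C6 is fully substituted.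

## Compound list

1 | pentane-2,4-dione | CC(=O)CC(C)=O | starting material
2 | methyl propiolate | COC(=O)C#C | starting material
3 | methyl (2E)-4-acetyl-5-oxohex-2-enoate (Michael adduct, not isolated) | COC(=O)/C=C/C(C(C)=O)C(C)=O | intermediate
4 | 5-acetyl-6-methyl-2H-pyran-2-one | CC(=O)C1=C(C)OC(=O)C=C1 | intermediate
5 | 4-methoxy-6-methyl-2H-pyran-2-one | COC1=CC(=O)OC(C)=C1 | starting material
6 | methyl 2-(4-methoxy-2-oxo-2H-pyran-6-yl)acetate | COC(=O)CC1=CC(OC)=CC(=O)O1 | intermediate
7 | (2Z)-4-acetyl-7-methoxy-6-(4-methoxy-2-oxo-2H-pyran-6-yl)-5-methyl-7-oxohepta-2,4-dienoic acid (C4=C5 geometry and C6 configuration equilibrate, not isolated) | OC(=O)/C=C\C(C(C)=O)=C(C)C(C(=O)OC)C1=CC(OC)=CC(=O)O1 | intermediate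
8 | (2Z)-3-[2,4-dihydroxy-5-(4-methoxy-2-oxo-2H-pyran-6-yl)-6-methylphenyl]prop-2-enoic acid (not isolated) | OC(=O)/C=C\c1c(O)cc(O)c(c1C)-c1cc(OC)cc(=O)o1 | intermediate
9 | 7-hydroxy-6-(4-methoxy-2-oxo-2H-pyran-6-yl)-5-methyl-2H-chromen-2-one | COc1cc(-c2c(O)cc3c(c2C)C=CC(=O)O3)oc(=O)c1 | intermediate
10 | 4-hydroxyphenylboronic acid | OB(O)c1ccc(O)cc1 | starting material
11 | (4R)-7-hydroxy-4-(4-hydroxyphenyl)-6-(4-methoxy-2-oxo-2H-pyran-6-yl)-5-methyl-3,4-dihydro-2H-chromen-2-one | COc1cc(-c2c(O)cc3c(c2C)[C@@H](c2ccc(O)cc2)CC(=O)O3)oc(=O)c1 | target

## Step count and risks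

Total step count: 4. Longest linear sequence: 3 (step 1 or step 2, then steps 3 and 4).

**Step 3 (highest risk).**
- The bulky carbanion may attack C2 or C4 of 4 instead of the methyl-bearing C6.
- The dienolate oxygen may close on the ester in place of the acetyl carbon.
- Long heating may turn the cis acid trans.

The fallback sets out from 1 and 6 and comes back at 9. It builds the two rings one after the other.
- Acetylacetone 1 is converted into (E)-4-methoxypent-3-en-2-one F1 (HC(OMe)3, cat. TsOH, MeOH).
- The potassium enolate of 6 adds to this unhindered acyclic β-methoxyenone and loses methoxide.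
- The same Dieckmann step then closes it to 6-(2,4-dihydroxy-6-methylphenyl)-4-methoxy-2H-pyran-2-one F2.
- Ring B is closed separately by hydroarylation–lactonisation with methyl propiolate 2 (Pd(OAc)2, divalent palladium, TFA–CH2Cl2, rt). The small electrophile enters para to the 2-OH, next to the methyl group, and this gives 9.

**Step 4.**
- The 5-methyl group crowds C4 and the 7-OH lowers the electrophilicity of the coumarin.
- The electron-rich boronic acid protodeboronates.

The fallback sets out from 9 and comes back at 11. It separates C–C bond formation from the stereo-defining event.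
- An oxidative Heck arylation of 9 with 10 (Pd(OAc)2, 1,10-phenanthroline, O2, DMF, 80 °C) gives 7-hydroxy-4-(4-hydroxyphenyl)-6-(4-methoxy-2-oxo-2H-pyran-6-yl)-5-methyl-2H-chromen-2-one F3.
- An enantioselective copper hydride conjugate reduction follows (Cu(OAc)2, DTBM-SEGPHOS, (EtO)2MeSiH, t-BuOH, toluene, then a mild acid work-up to free the phenols).
- The ligand antipode is chosen so that hydride reaches the face that leaves C4 as R, which gives 11.

**Step 2.**
- O-acylation, double acylation or metalation at C3 may compete with acylation of the exocyclic carbon.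

The fallback sets out from 5 and comes back at 6. It reverses the polarity of the side-chain carbon.
- Radical bromination of 5 (NBS, dibenzoyl peroxide, PhCF3, reflux) gives 6-(bromomethyl)-4-methoxy-2H-pyran-2-one F4.
- Palladium-catalysed methoxycarbonylation of F4 (PdCl2(PPh3)2, CO 1 atm, MeOH, K2CO3, 50 °C) gives 6.

## Further compounds

F1 | step 3 | (E)-4-methoxypent-3-en-2-one | CO/C(C)=C/C(C)=O
F2 | step 3 | 6-(2,4-dihydroxy-6-methylphenyl)-4-methoxy-2H-pyran-2-one | COc1cc(-c2c(O)cc(O)cc2C)oc(=O)c1
F3 | step 4 | 7-hydroxy-4-(4-hydroxyphenyl)-6-(4-methoxy-2-oxo-2H-pyran-6-yl)-5-methyl-2H-chromen-2-one | COc1cc(-c2c(O)cc3c(c2C)C(c2ccc(O)cc2)=CC(=O)O3)oc(=O)c1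
F4 | step 2 | 6-(bromomethyl)-4-methoxy-2H-pyran-2-one | COC1=CC(=O)OC(CBr)=C1
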